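**Strategy.** The 3-methylfuran-2(5H)-one ring (O1, C2=O, C3–CH3, C4H=, C5H) is treated as the cycloisomer of a 2-methyl-2,3-allenoic acid. The ring bond O1–C5 and the stereocentre C5 are made together, in the last step, by Ag(I)-catalysed 5-endo closure of the carboxyl oxygen onto the allene terminus, which turns the allene axis into the (R)-centre. The precursor is the acyclic (aR)-allenoic acid, an isomer of the target that already carries the enone and the coumarin ether. Its axis comes from an (S)-propargylic carbinol by anti-SN2′ Pd hydroxycarbonylation of the mesylate (centre → axis → centre). The carbinol is set by Brown-type 2-bromoallylboration of but-2-ynal.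

Key step: step 6

Assumption: 7-hydroxy-8-methoxycoumarin (daphnetin 8-methyl ether) and but-2-ynal are bought as catalogue compounds; B-bromodiisopinocampheylborane is made in the flask from (+)-α-pinene and BH2Br·SMe2.

**Step 1**
Reactants: 1 but-2-ynal; 2 allene (propa-1,2-diene)
Product: 5 (4S)-2-bromohept-1-en-5-yn-4-ol, via B-(2-bromoallyl)diisopinocampheylborane 3 (not isolated), via diisopinocampheylborinate of the carbinol 4 (not isolated)
Conditions: (+)-α-pinene (2.1 equiv), BH2Br·SMe2, CH2Cl2, 0 °C → rt; 2, −78 → 0 °C; 1, Et2O, −78 °C; NaOH, H2O2, 0 °C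
Reagents that add atoms: bromoborane–dimethyl sulfide complex, C[S+](C)[BH2-]Br
Why: Brown allylboration: the 2-bromoallyl group made by bromoboration of allene should be transferred through a closed chair (Zimmerman–Traxler) transition state, and the isopinocampheyl groups derived from (+)-α-pinene direct it to the Si face of the ynal, which sets the (4S)-carbinol.

**Step 2**
Reactants: 5 (4S)-2-bromohept-1-en-5-yn-4-ol; 6 2-chloro-N-methoxy-N-methylacetamide
Product: 8 (5S)-1-chloro-5-hydroxy-3-methylideneoct-6-yn-2-one, via O,C-dilithio derivative of the bromo alcohol 7 (not isolated)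
Conditions: MeLi (1.0 equiv), Et2O, −78 °C; t-BuLi (2.1 equiv), −78 °C; 6, −78 → −40 °C; aq. NH4Cl
Reagents that add atoms: none
Why: Bromine–lithium exchange on the preformed lithium alkoxide should give a 2-lithioalkene that acylates the Weinreb amide only once, because the chelated tetrahedral adduct persists until work-up (Weinreb ketone synthesis); the carbinol centre is not touched.

**Step 3**
Reactants: 8 (5S)-1-chloro-5-hydroxy-3-methylideneoct-6-yn-2-one; 9 7-hydroxy-8-methoxy-2H-chromen-2-one
Product: 10 7-{[(5S)-5-hydroxy-3-methylidene-2-oxooct-6-yn-1-yl]oxy}-8-methoxy-2H-chromen-2-one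
Conditions: K2CO3, KI (cat.), acetone, 0 °C → rt
Reagents that add atoms: none
Why: Williamson ether synthesis: carbonate deprotonates only the acidic coumarin phenol, and Finkelstein-assisted SN2 displacement at the α-halo ketone should be much faster than reversible oxa-Michael addition to the enone.

**Step 4**
Reactants: 10 7-{[(5S)-5-hydroxy-3-methylidene-2-oxooct-6-yn-1-yl]oxy}-8-methoxy-2H-chromen-2-one
Product: 11 (4S)-8-[(8-methoxy-2-oxo-2H-chromen-7-yl)oxy]-6-methylidene-7-oxooct-2-yn-4-yl methanesulfonate
Conditions: MsCl, Et3N, CH2Cl2, −78 → −40 °C; used crude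
Reagents that add atoms: methanesulfonyl chloride, CS(=O)(=O)Cl
Why: O-sulfonylation of the secondary propargylic alcohol at low temperature breaks no bond to the stereocentre, so the (S)-configuration is retained.

**Step 5**
Reactants: 11 (4S)-8-[(8-methoxy-2-oxo-2H-chromen-7-yl)oxy]-6-methylidene-7-oxooct-2-yn-4-yl methanesulfonate
Product: 12 (aR)-8-[(8-methoxy-2-oxo-2H-chromen-7-yl)oxy]-2-methyl-6-methylidene-7-oxoocta-2,3-dienoic acid (viewed along the axis from C2, the sequence CO2H → CH3 → C5H2 runs clockwise)
Conditions: Pd(PPh3)4 (5 mol%), CO (1 atm), THF/H2O, rt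
Reagents that add atoms: carbon monoxide, [C-]#[O+]; water, O
Why: Pd(0)-catalysed propargylic hydroxycarbonylation: Pd(0) should ionise the mesylate by anti-SN2′ attack to a configurationally defined allenyl–palladium species, CO inserts with retention and water cleaves the acyl–palladium bond, so the (S)-centre is translated into the (aR)-axis under neutral conditions that the enone and coumarin tolerate.

**Step 6**
Reactants: 12 (aR)-8-[(8-methoxy-2-oxo-2H-chromen-7-yl)oxy]-2-methyl-6-methylidene-7-oxoocta-2,3-dienoic acid
Product: 13 8-methoxy-7-({3-[((2R)-4-methyl-5-oxo-2,5-dihydrofuran-2-yl)methyl]-2-oxobut-3-en-1-yl}oxy)-2H-chromen-2-one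
Conditions: AgNO3 (10 mol%), acetone, rt, dark
Reagents that add atoms: none
Why: Ag(I) coordinates the electron-richer distal C3=C4 π-bond of the 2,3-allenoic acid on the face away from the carboxyl group, the carboxyl oxygen adds anti to silver at the allene terminus (the future ring C5), and protodemetalation of the vinyl–silver lactone releases the furan-2(5H)-one and the catalyst. The closest known reaction type is the Ag(I)- or Au-catalysed cycloisomerisation of 2,3-allenoic acids to butenolides with axis-to-centre chirality transfer. The furanone ring is closed in the 5-endo-trig mode by forming the O1–C5 bond. The new stereocentre C5 is controlled by the allene axis alone: the ring forms in the plane of the carboxyl-bearing terminus while H and CH2 at the other terminus stay above and below it, so (aR) should give (5R). The step needs O-attack at the allene rather than at the enone or by the ketone oxygen; this is secured because only the carboxyl is placed for five-membered closure and the electron-poor enone and coumarin are not π-activated by Ag(I), and the neutral medium leaves the acidic γ-hydrogen at C5 of the product untouched.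

**Compound list**
1 | but-2-ynal | CC#CC=O | starting material
2 | allene (propa-1,2-diene) | C=C=C | starting material
3 | B-(2-bromoallyl)diisopinocampheylborane, Ipc groups from (+)-α-pinene | C=C(Br)CB([C@@H]1C[C@@H]2C[C@H]([C@H]1C)C2(C)C)[C@@H]1C[C@@H]2C[C@H]([C@H]1C)C2(C)C | intermediate (not isolated)
4 | (4S)-2-bromohept-1-en-5-yn-4-yl diisopinocampheylborinate | CC#C[C@@H](OB([C@@H]1C[C@@H]2C[C@H]([C@H]1C)C2(C)C)[C@@H]1C[C@@H]2C[C@H]([C@H]1C)C2(C)C)CC(Br)=C | intermediate (not isolated)
5 | (4S)-2-bromohept-1-en-5-yn-4-ol | CC#C[C@@H](O)CC(Br)=C | intermediate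
6 | 2-chloro-N-methoxy-N-methylacetamide | ClCC(=O)N(C)OC | starting material
7 | lithium (4S)-2-lithiohept-1-en-5-yn-4-olate (O,C-dilithio derivative of 5) | CC#C[C@@H](O[Li])CC(=C)[Li] | intermediate (not isolated)
8 | (5S)-1-chloro-5-hydroxy-3-methylideneoct-6-yn-2-one | CC#C[C@@H](O)CC(=C)C(=O)CCl | intermediate
9 | 7-hydroxy-8-methoxy-2H-chromen-2-one (daphnetin 8-methyl ether) | COc1c(O)ccc2ccc(=O)oc12 | starting material
10 | 7-{[(5S)-5-hydroxy-3-methylidene-2-oxooct-6-yn-1-yl]oxy}-8-methoxy-2H-chromen-2-one | CC#C[C@@H](O)CC(=C)C(=O)COc1ccc2ccc(=O)oc2c1OC | intermediate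
11 | (4S)-8-[(8-methoxy-2-oxo-2H-chromen-7-yl)oxy]-6-methylidene-7-oxooct-2-yn-4-yl methanesulfonate | CC#C[C@@H](OS(C)(=O)=O)CC(=C)C(=O)COc1ccc2ccc(=O)oc2c1OC | intermediate
12 | (aR)-8-[(8-methoxy-2-oxo-2H-chromen-7-yl)oxy]-2-methyl-6-methylidene-7-oxoocta-2,3-dienoic acid | CC(C(O)=O)=[C@@]=C([H])CC(=C)C(=O)COc1ccc2ccc(=O)oc2c1OC | intermediate
13 | 8-methoxy-7-({3-[((2R)-4-methyl-5-oxo-2,5-dihydrofuran-2-yl)methyl]-2-oxobut-3-en-1-yl}oxy)-2H-chromen-2-one | C=C(C[C@@H]1C=C(C)C(=O)O1)C(=O)COc1ccc2ccc(=O)oc2c1OC | target

**Step count and risks**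
Total steps: 6. Longest linear sequence: 6 (steps 1–6).

Steps most likely to fail:

1. Step 2. The vinyllithium may be quenched by incompletely deprotonated hydroxyl, or the free γ-hydroxy α-chloro enone may cyclise or polymerise during work-up. Fallback (protecting-group route in place of the dianion): setting out from 5, silylation (TBSCl, imidazole, DMF) should give the silyl ether (4S)-2-bromo-4-(tert-butyldimethylsilyloxy)hept-1-en-5-yne F1. Bromine–lithium exchange (t-BuLi, Et2O, −78 °C) and acylation with 6 should give the silyl-protected chloromethyl enone F2. Williamson etherification with 9 (K2CO3, KI, acetone) should give the silyl-protected aryl ether F3, and desilylation with HF·pyridine (THF, 0 °C) comes back to the route at 10.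

2. Step 5. Triphenylphosphine may add to the exocyclic enone and stall the catalyst, or slow CO capture may let the allenyl–palladium intermediate lose configuration. Fallback (carbonylation and ring closure before the enone exists): setting out from 5, mesylation should give (4S)-2-bromohept-1-en-5-yn-4-yl methanesulfonate F4. Pd(PPh3)4/CO/H2O at rt, where the 2-bromoalkene should stay inert, should give (aR)-6-bromo-2-methylhepta-2,3,6-trienoic acid F5, and AgNO3 in acetone should close it to (5R)-5-(2-bromoprop-2-en-1-yl)-3-methylfuran-2(5H)-one F6. Separately, 9 is alkylated with bromoacetaldehyde diethyl acetal (K2CO3, DMF, 90 °C) to 7-(2,2-diethoxyethoxy)-8-methoxy-2H-chromen-2-one F7 and hydrolysed (aq. HCl, THF) to [(8-methoxy-2-oxo-2H-chromen-7-yl)oxy]acetaldehyde F8. Nozaki–Hiyama–Kishi coupling of F6 with F8 (CrCl2, NiCl2 cat., DMF) should give the allylic alcohol F9 as a mixture of carbinol epimers, and Dess–Martin oxidation comes back to the route at 13.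

3. Step 1. Facial discrimination may be poor with the sterically small alkynyl aldehyde, or bromoboration of allene by the hindered bromoborane may be sluggish. Fallback (catalyst-controlled reduction in place of reagent-controlled allylation): setting out from 1, indium-mediated Barbier addition of 2,3-dibromopropene (In, THF/H2O) should give racemic 2-bromohept-1-en-5-yn-4-ol F10. Dess–Martin oxidation should give 6-bromohept-6-en-2-yn-4-one F11, and Noyori transfer hydrogenation with (S,S)-TsDPEN–Ru(p-cymene) in i-PrOH comes back to the route at 5.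

**Further compounds**
F1 | step 2 | (4S)-2-bromo-4-(tert-butyldimethylsilyloxy)hept-1-en-5-yne | CC#C[C@@H](O[Si](C)(C)C(C)(C)C)CC(Br)=C
F2 | step 2 | (5S)-5-(tert-butyldimethylsilyloxy)-1-chloro-3-methylideneoct-6-yn-2-one | CC#C[C@@H](O[Si](C)(C)C(C)(C)C)CC(=C)C(=O)CCl
F3 | step 2 | 7-{[(5S)-5-(tert-butyldimethylsilyloxy)-3-methylidene-2-oxooct-6-yn-1-yl]oxy}-8-methoxy-2H-chromen-2-one | CC#C[C@@H](O[Si](C)(C)C(C)(C)C)CC(=C)C(=O)COc1ccc2ccc(=O)oc2c1OC
F4 | step 5 | (4S)-2-bromohept-1-en-5-yn-4-yl methanesulfonate | CC#C[C@@H](OS(C)(=O)=O)CC(Br)=C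
F5 | step 5 | (aR)-6-bromo-2-methylhepta-2,3,6-trienoic acid | CC(C(O)=O)=[C@@]=C([H])CC(Br)=C
F6 | step 5 | (5R)-5-(2-bromoprop-2-en-1-yl)-3-methylfuran-2(5H)-one | C=C(Br)C[C@@H]1C=C(C)C(=O)O1
F7 | step 5 | 7-(2,2-diethoxyethoxy)-8-methoxy-2H-chromen-2-one | CCOC(COc1ccc2ccc(=O)oc2c1OC)OCC
F8 | step 5 | [(8-methoxy-2-oxo-2H-chromen-7-yl)oxy]acetaldehyde | O=CCOc1ccc2ccc(=O)oc2c1OC
F9 | step 5 | 7-({2-hydroxy-3-[((2R)-4-methyl-5-oxo-2,5-dihydrofuran-2-yl)methyl]but-3-en-1-yl}oxy)-8-methoxy-2H-chromen-2-one, carbinol epimers | C=C(C[C@@H]1C=C(C)C(=O)O1)C(O)COc1ccc2ccc(=O)oc2c1OC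
F10 | step 1 | racemic 2-bromohept-1-en-5-yn-4-ol | CC#CC(O)CC(Br)=C
F11 | step 1 | 6-bromohept-6-en-2-yn-4-one | CC#CC(=O)CC(Br)=C
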